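A direct plan would acylate a lithiated, MOM-protected 2-prenylphloroglucinol methyl ether with a p-coumaric Weinreb amide to give the protected chalcone A1, epoxidise the enone asymmetrically, and let acid remove the acetals and close ring C through O1–C2 to the dihydroflavonol A2.
Borohydride would then give the 4α-ol A3, and dilute acid would be needed to epimerise C4.
Its weakest steps would be these:
(a) the acid step that deprotects, opens the epoxide and closes ring C: ring size (6-endo against 5-exo), the C2 configuration (SN2 against SN1 at a p-oxybenzylic carbon) and the ortho-prenylphenol (chroman formation) would all be left to one pot;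
(b) the C4 carbinol: hydride reduction of A2 would give the wrong epimer A3, and its correction by SN1 ionisation would be an equilibrium with recycling, run on the last, self-condensing intermediate;
(c) the acetal protections and the acyl activation: four operations that add no skeletal bond, spent around an epoxidation of a twisted 2',6'-disubstituted chalcone.

**Plan of the new route**
The retrosynthesis cuts C4–C4a first (ring C), then O1–C2 (an intermolecular SN2 ether bond), then C8–prenyl; C2 and C3 come from one Sharpless epoxidation and C4 is created in the ring closure.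
Rings A and B are bought as benzene rings; ring C is the only ring made and closes from its carbon end onto an aryl ether already in place, so there is no chalcone, no chromanone, no hydride reduction and no epimerisation, and C4 enters directly as the carbinol.
The enabling feature: the 7-OH is para to C4a, so the 7-phenoxide makes C4a the carbon end of a vinylogous enolate six atoms from C4; C8 carries the prenyl group, so only one ortho carbon can cyclise.
The ring A block 7 is mirror-symmetric, so neither its two hydroxyls nor its two ring CH positions need to be told apart, and the peri 5-OMe should push the C4 oxygen pseudo-axial (3,4-cis).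
The only strong acid of the route acts on the simple arene 6, before any stereocentre exists.
Key step: step 10

Remark on the chemistry: 4β is read as the 3,4-cis (4S) carbinol of the SMILES; epoxide 12 and aldehyde 15 are assumed to be used without storage.

**Step 1**
Reactants: 1 5-methoxyresorcinol; 2 chloromethyl methyl ether
Product: 3 1-methoxy-3,5-bis(methoxymethoxy)benzene
Conditions: MOMCl (2.5 equiv), i-Pr2NEt (3 equiv), CH2Cl2, 0 °C to rt
Reagents that add atoms: chloromethyl methyl ether, COCCl
Why: Double O-alkylation of the phenols (Williamson type) gives the bis-acetal whose two OMOM groups direct the lithiation of step 2; no stereocentre is involved.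

**Step 2**
Reactants: 3 1-methoxy-3,5-bis(methoxymethoxy)benzene; 4 prenyl bromide
Product: 6 5-methoxy-1,3-bis(methoxymethoxy)-2-(3-methylbut-2-enyl)benzene, via aryllithium 5 (not isolated)
Conditions: n-BuLi (1.1 equiv), THF, 0 °C, 1 h; then CuI (10 mol %), prenyl bromide (1.2 equiv), −78 °C to rt
Reagents that add atoms: prenyl bromide, CC(C)=CCBr; n-butyllithium, [Li]CCCC (lithium of 5 only)
Why: Directed ortho-metalation takes the proton between the two chelating OMOM groups, and copper-catalysed SN2 allylation at the primary carbon of prenyl bromide gives the linear prenyl arene, which is mirror-symmetric.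

**Step 3**
Reactants: 6 5-methoxy-1,3-bis(methoxymethoxy)-2-(3-methylbut-2-enyl)benzene
Product: 7 5-methoxy-2-(3-methylbut-2-enyl)benzene-1,3-diol
Conditions: HCl (0.5 M in MeOH), rt to 40 °C, 2–4 h; NaHCO3 quench
Reagents that add atoms: none
Why: Acid-catalysed acetal methanolysis frees both phenols while the prenyl alkene should survive dilute methanolic HCl near room temperature (chroman formation needs stronger acid or heat).

**Step 4**
Reactants: 8 (E)-p-coumaric acid; 9 allyl bromide
Product: 10 allyl (E)-3-[4-(allyloxy)phenyl]acrylate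
Conditions: allyl bromide (2.5 equiv), K2CO3 (3 equiv), DMF, rt to 50 °C
Reagents that add atoms: allyl bromide, C=CCBr
Why: Carboxylate and phenoxide O-alkylation in one operation; the aryl allyl ether is inert to hydride, peroxide, base and oxoammonium and is removed at the end under neutral palladium catalysis, and the allyl ester is consumed in step 5.

**Step 5**
Reactants: 10 allyl (E)-3-[4-(allyloxy)phenyl]acrylate
Product: 11 (E)-3-[4-(allyloxy)phenyl]prop-2-en-1-ol
Conditions: i-Bu2AlH (2.3 equiv), CH2Cl2, −78 to 0 °C; Rochelle salt work-up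
Reagents that add atoms: none
Why: 1,2-Reduction of the enoate by i-Bu2AlH gives the E-allylic alcohol needed for the directed epoxidation; the aryl allyl ether is untouched.

**Step 6**
Reactants: 11 (E)-3-[4-(allyloxy)phenyl]prop-2-en-1-ol
Product: 12 [(2S,3S)-3-(4-allyloxyphenyl)oxiran-2-yl]methanol
Conditions: Ti(OiPr)4 (10 mol %), L-(+)-diisopropyl tartrate (14 mol %), t-BuOOH (2 equiv, in decane), 4 Å sieves, CH2Cl2, −20 °C; aqueous NaOH/brine work-up, Et3N-deactivated silica or used crude
Reagents that add atoms: tert-butyl hydroperoxide, CC(C)(C)OO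
Why: Sharpless asymmetric epoxidation: the titanium tartrate complex oxidises only the alkene of the allylic alcohol (not the allyl ether), and L-(+)-tartrate delivers oxygen to the face that gives the (2S,3S) epoxide, whose two carbons become C2 and C3 of the flavan.

**Step 7**
Reactants: 7 5-methoxy-2-(3-methylbut-2-enyl)benzene-1,3-diol; 12 [(2S,3S)-3-(4-allyloxyphenyl)oxiran-2-yl]methanol
Product: 13 (2S,3R)-3-[4-(allyloxy)phenyl]-3-[3-hydroxy-5-methoxy-2-(3-methylbut-2-enyl)phenoxy]propane-1,2-diol
Conditions: 7 (2.5 equiv, excess recovered), Cs2CO3 (0.3 equiv), degassed DMF, 60 °C, Ar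
Reagents that add atoms: epoxy alcohol 12, OC[C@@H]1O[C@H]1c1ccc(OCC=C)cc1
Why: SN2 opening of the 3-aryl-2,3-epoxy alcohol by a phenoxide at the benzylic carbon (the known regiochemistry for 3-arylglycidols, reinforced by the p-alkoxy group) forms O1–C2 with inversion, so the trans epoxide gives the erythro ether (future 2R, 2,3-trans) while the carbinol carbon keeps its configuration (future 3S); the two hydroxyls of 7 are equivalent, so only double alkylation has to be suppressed by the excess of 7.

**Step 8**
Reactants: 13 (2S,3R)-3-[4-(allyloxy)phenyl]-3-[3-hydroxy-5-methoxy-2-(3-methylbut-2-enyl)phenoxy]propane-1,2-diol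
Product: 14 3-{[(1R,2S)-1-[4-(allyloxy)phenyl]-2,3-dihydroxypropyl]oxy}-5-methoxy-2-(3-methylbut-2-enyl)phenyl acetate
Conditions: Ac2O (1.05 equiv), 1 M aq NaOH (1.1 equiv), THF, 0 °C, 10 min
Reagents that add atoms: acetic anhydride, CC(=O)OC(C)=O
Why: Chemoselective acetylation of the phenoxide in water (Schotten–Baumann type), to which the aliphatic diol is inert, shields the electron-rich phenol from the oxidant of step 9 and stores the nucleophile of step 10 in latent form.

**Step 9**
Reactants: 14 3-{[(1R,2S)-1-[4-(allyloxy)phenyl]-2,3-dihydroxypropyl]oxy}-5-methoxy-2-(3-methylbut-2-enyl)phenyl acetate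
Product: 15 3-{[(1R,2R)-1-[4-(allyloxy)phenyl]-2-hydroxy-3-oxopropyl]oxy}-5-methoxy-2-(3-methylbut-2-enyl)phenyl acetate
Conditions: TEMPO (0.2 equiv), PhI(OAc)2 (1.1 equiv), dry CH2Cl2, 0 °C to rt; Na2S2O3/NaHCO3 wash; used crude at once
Reagents that add atoms: none
Why: TEMPO/PhI(OAc)2 oxidation, in which the oxoammonium ion selects the primary over the flanked secondary carbinol and stops at the aldehyde in dry CH2Cl2; the aryl acetate, allyl ether, prenyl alkene and the C3 stereocentre should be unaffected by the weakly acidic medium.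

**Step 10**
Reactants: 15 3-{[(1R,2R)-1-[4-(allyloxy)phenyl]-2-hydroxy-3-oxopropyl]oxy}-5-methoxy-2-(3-methylbut-2-enyl)phenyl acetate
Product: 17 (2R,3S,4S)-2-[4-(allyloxy)phenyl]-5-methoxy-8-(3-methylbut-2-enyl)chromane-3,4,7-triol, via phenoxide aldehyde 16 (not isolated)
Conditions: K2CO3 (0.3 equiv), degassed MeOH (5 mM), 0 °C to rt, Ar; pH 7 phosphate quench; Et3N-deactivated silica
Reagents that add atoms: none
Why: Methanolysis of the aryl acetate frees the 7-phenoxide of 16, whose charge is delocalised to the para carbon C4a, and this carbon adds to the aldehyde six atoms away (C4a–C8a–O1–C2–C3–C4) before the dienone re-aromatises. The closest known reaction types are the Lederer–Manasse hydroxyalkylation of phenolates, the addition of metal phenolates to alpha-oxygenated aldehydes and intramolecular Marschalk ring closures. Ring C closes in the 6-(enolendo)-exo-trig mode through the new C4–C4a bond, and no other ring size is possible because C8 carries the prenyl group. The new C4 stereocentre is controlled by the C3 carbinol in a half-chair transition state with the C2 aryl group and the C3 oxygen equatorial: the C3–O bond lies anti to the forming bond (Felkin–Anh polar model) and the carbonyl oxygen takes the pseudo-axial site away from the peri 5-methoxy group, which should give the 3,4-cis (4S) carbinol, and retro-aldol equilibration under the same conditions should favour the same isomer. The step needs ring closure to outrun enolisation of the alpha-hydroxy aldehyde (C3 epimerisation, loss of the aryloxide by beta-elimination) and intermolecular aldol addition, which substoichiometric base, low temperature and high dilution should secure; the B-ring phenol stays allylated so that no p-quinone methide can expel the A-ring aryloxide.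

**Step 11**
Reactants: 17 (2R,3S,4S)-2-[4-(allyloxy)phenyl]-5-methoxy-8-(3-methylbut-2-enyl)chromane-3,4,7-triol
Product: 18 (2R,3S,4S)-2-(4-hydroxyphenyl)-5-methoxy-8-(3-methylbut-2-enyl)chromane-3,4,7-triol (5-O-methyl-8-prenylafzelechin-4β-ol)
Conditions: Pd(PPh3)4 (5 mol %), morpholine (10 equiv), degassed THF, rt, Ar; Sephadex LH-20
Reagents that add atoms: none
Why: Tsuji–Trost-type deallylation: zerovalent palladium ionises the aryl allyl ether and morpholine captures the allyl group; the acid-free, room-temperature conditions should leave the labile benzylic C4 carbinol, the prenyl alkene (no leaving group) and all three stereocentres untouched.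

**Compound list**
1 | 5-methoxyresorcinol (5-methoxybenzene-1,3-diol) | COc1cc(O)cc(O)c1 | starting material
2 | chloromethyl methyl ether | COCCl | starting material
3 | 1-methoxy-3,5-bis(methoxymethoxy)benzene | COCOc1cc(OC)cc(OCOC)c1 | intermediate
4 | prenyl bromide (1-bromo-3-methylbut-2-ene) | CC(C)=CCBr | starting material
5 | [4-methoxy-2,6-bis(methoxymethoxy)phenyl]lithium | [Li]c1c(OCOC)cc(OC)cc1OCOC | intermediate
6 | 5-methoxy-1,3-bis(methoxymethoxy)-2-(3-methylbut-2-enyl)benzene | COCOc1cc(OC)cc(OCOC)c1CC=C(C)C | intermediate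
7 | 5-methoxy-2-(3-methylbut-2-enyl)benzene-1,3-diol | COc1cc(O)c(CC=C(C)C)c(O)c1 | intermediate
8 | (E)-p-coumaric acid | OC(=O)/C=C/c1ccc(O)cc1 | starting material
9 | allyl bromide | C=CCBr | starting material
10 | allyl (E)-3-[4-(allyloxy)phenyl]acrylate | C=CCOC(=O)/C=C/c1ccc(OCC=C)cc1 | intermediate
11 | (E)-3-[4-(allyloxy)phenyl]prop-2-en-1-ol | OC/C=C/c1ccc(OCC=C)cc1 | intermediate
12 | [(2S,3S)-3-(4-allyloxyphenyl)oxiran-2-yl]methanol (trans) | OC[C@@H]1O[C@H]1c1ccc(OCC=C)cc1 | intermediate
13 | (2S,3R)-3-[4-(allyloxy)phenyl]-3-[3-hydroxy-5-methoxy-2-(3-methylbut-2-enyl)phenoxy]propane-1,2-diol | OC[C@H](O)[C@H](Oc1cc(OC)cc(O)c1CC=C(C)C)c1ccc(OCC=C)cc1 | intermediate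
14 | 3-{[(1R,2S)-1-[4-(allyloxy)phenyl]-2,3-dihydroxypropyl]oxy}-5-methoxy-2-(3-methylbut-2-enyl)phenyl acetate | OC[C@H](O)[C@H](Oc1cc(OC)cc(OC(C)=O)c1CC=C(C)C)c1ccc(OCC=C)cc1 | intermediate
15 | 3-{[(1R,2R)-1-[4-(allyloxy)phenyl]-2-hydroxy-3-oxopropyl]oxy}-5-methoxy-2-(3-methylbut-2-enyl)phenyl acetate | O=C[C@H](O)[C@H](Oc1cc(OC)cc(OC(C)=O)c1CC=C(C)C)c1ccc(OCC=C)cc1 | intermediate
16 | (2R,3R)-3-[4-(allyloxy)phenyl]-2-hydroxy-3-[3-hydroxy-5-methoxy-2-(3-methylbut-2-enyl)phenoxy]propanal (present as its 7-phenoxide) | O=C[C@H](O)[C@H](Oc1cc(OC)cc(O)c1CC=C(C)C)c1ccc(OCC=C)cc1 | intermediate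
17 | (2R,3S,4S)-2-[4-(allyloxy)phenyl]-5-methoxy-8-(3-methylbut-2-enyl)chromane-3,4,7-triol (2,3-trans-3,4-cis) | COc1cc(O)c(CC=C(C)C)c2c1[C@H](O)[C@H](O)[C@@H](c1ccc(OCC=C)cc1)O2 | intermediate
18 | (2R,3S,4S)-2-(4-hydroxyphenyl)-5-methoxy-8-(3-methylbut-2-enyl)chromane-3,4,7-triol (5-O-methyl-8-prenylafzelechin-4β-ol) | COc1cc(O)c(CC=C(C)C)c2c1[C@H](O)[C@H](O)[C@@H](c1ccc(O)cc1)O2 | target

**Count and risks**
Total: 11 steps. Longest linear sequence: 8 steps (1, 2, 3, 7, 8, 9, 10, 11).

Step 10 is the most likely to fail. Enolisation of the alpha-hydroxy aldehyde (epimerisation at C3, beta-elimination of the A-ring aryloxide) may outrun ring closure, or the two faces of the aldehyde may be poorly differentiated. The fallback makes the two bonds of ring C in the reverse order; it sets out from 12 and 7 and returns at 17. Parikh–Doering oxidation of 12 (SO3·pyridine, DMSO, i-Pr2NEt, 0 °C) would give (2R,3S)-3-[4-(allyloxy)phenyl]oxirane-2-carbaldehyde F1. The aryloxytitanium triisopropoxide made from 7 and Ti(OiPr)4 would add through its ortho carbon to F1 (ortho-specific hydroxyalkylation of a metal phenoxide, non-chelated Felkin–Anh anti addition) to give (S)-[2,4-dihydroxy-6-methoxy-3-(3-methylbut-2-enyl)phenyl]{(2S,3S)-3-[4-(allyloxy)phenyl]oxiran-2-yl}methanol F2. The phenol ortho to the new carbinol would then open the epoxide at the p-alkoxybenzylic carbon (6-endo, inversion; catalytic PPTS, CH2Cl2, 0 °C) to give 17.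

Step 9 is second. Over-oxidation to the hydroxy acid or cleavage of the C–C bond may occur, and the free alpha-hydroxy aldehyde may dimerise or epimerise on handling. The fallback singles out the primary carbinol by silylation instead of by the oxidant; it sets out from 14 and returns at 17. Silylation (TBSCl, imidazole, DMF, 0 °C) would give 3-{[(1R,2S)-1-[4-(allyloxy)phenyl]-3-[tert-butyl(dimethyl)silyloxy]-2-hydroxypropyl]oxy}-5-methoxy-2-(3-methylbut-2-enyl)phenyl acetate F3. Acetylation (Ac2O, pyridine, DMAP) would give (1R,2S)-1-[3-acetoxy-5-methoxy-2-(3-methylbut-2-enyl)phenoxy]-1-[4-(allyloxy)phenyl]-3-[tert-butyl(dimethyl)silyloxy]propan-2-yl acetate F4. Desilylation under acidic fluoride, to suppress acetyl migration (HF·pyridine, THF/pyridine), would give (1R,2S)-1-[3-acetoxy-5-methoxy-2-(3-methylbut-2-enyl)phenoxy]-1-[4-(allyloxy)phenyl]-3-hydroxypropan-2-yl acetate F5. Dess–Martin periodinane with NaHCO3 would give (1R,2R)-1-[3-acetoxy-5-methoxy-2-(3-methylbut-2-enyl)phenoxy]-1-[4-(allyloxy)phenyl]-3-oxopropan-2-yl acetate F6. Under the conditions of step 10, F6 would lose both acetates and close ring C to 17.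

Step 7 is third. Base-induced migration of the epoxide (Payne rearrangement) followed by attack at C1, C-alkylation of the ambident phenoxide, or double alkylation of 7 may erode the yield. The fallback uses an electrophile without a free hydroxyl and adjusts the oxidation level afterwards; it sets out from 10 and 7 and returns at 13. Asymmetric nucleophilic epoxidation of the enoate 10 (t-BuOOH, Y(OiPr)3, chiral biaryldiol ligand, Ph3As=O, ligand enantiomer chosen for the 2R,3S product; only the electron-poor alkene reacts) would give allyl (2R,3S)-3-[4-(allyloxy)phenyl]oxirane-2-carboxylate F7. Opening of F7 by 7 (Cs2CO3, DMF) at the benzylic beta-carbon, with inversion, would give allyl (2R,3R)-3-[4-(allyloxy)phenyl]-2-hydroxy-3-[3-hydroxy-5-methoxy-2-(3-methylbut-2-enyl)phenoxy]propanoate F8. Reduction of the ester (LiBH4, THF, 0 °C) would give 13.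

**Further compounds**
F1 | step 10 | (2R,3S)-3-[4-(allyloxy)phenyl]oxirane-2-carbaldehyde | O=C[C@@H]1O[C@H]1c1ccc(OCC=C)cc1
F2 | step 10 | (S)-[2,4-dihydroxy-6-methoxy-3-(3-methylbut-2-enyl)phenyl]{(2S,3S)-3-[4-(allyloxy)phenyl]oxiran-2-yl}methanol | COc1cc(O)c(CC=C(C)C)c(O)c1[C@H](O)[C@@H]1O[C@H]1c1ccc(OCC=C)cc1
F3 | step 9 | 3-{[(1R,2S)-1-[4-(allyloxy)phenyl]-3-[tert-butyl(dimethyl)silyloxy]-2-hydroxypropyl]oxy}-5-methoxy-2-(3-methylbut-2-enyl)phenyl acetate | CC(C)(C)[Si](C)(C)OC[C@H](O)[C@H](Oc1cc(OC)cc(OC(C)=O)c1CC=C(C)C)c1ccc(OCC=C)cc1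
F4 | step 9 | (1R,2S)-1-[3-acetoxy-5-methoxy-2-(3-methylbut-2-enyl)phenoxy]-1-[4-(allyloxy)phenyl]-3-[tert-butyl(dimethyl)silyloxy]propan-2-yl acetate | CC(C)(C)[Si](C)(C)OC[C@H](OC(C)=O)[C@H](Oc1cc(OC)cc(OC(C)=O)c1CC=C(C)C)c1ccc(OCC=C)cc1
F5 | step 9 | (1R,2S)-1-[3-acetoxy-5-methoxy-2-(3-methylbut-2-enyl)phenoxy]-1-[4-(allyloxy)phenyl]-3-hydroxypropan-2-yl acetate | OC[C@H](OC(C)=O)[C@H](Oc1cc(OC)cc(OC(C)=O)c1CC=C(C)C)c1ccc(OCC=C)cc1
F6 | step 9 | (1R,2R)-1-[3-acetoxy-5-methoxy-2-(3-methylbut-2-enyl)phenoxy]-1-[4-(allyloxy)phenyl]-3-oxopropan-2-yl acetate | O=C[C@H](OC(C)=O)[C@H](Oc1cc(OC)cc(OC(C)=O)c1CC=C(C)C)c1ccc(OCC=C)cc1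
F7 | step 7 | allyl (2R,3S)-3-[4-(allyloxy)phenyl]oxirane-2-carboxylate | C=CCOC(=O)[C@@H]1O[C@H]1c1ccc(OCC=C)cc1
F8 | step 7 | allyl (2R,3R)-3-[4-(allyloxy)phenyl]-2-hydroxy-3-[3-hydroxy-5-methoxy-2-(3-methylbut-2-enyl)phenoxy]propanoate | C=CCOC(=O)[C@H](O)[C@H](Oc1cc(OC)cc(O)c1CC=C(C)C)c1ccc(OCC=C)cc1
A1 | direct plan | (E)-1-[6-methoxy-2,4-bis(methoxymethoxy)-3-(3-methylbut-2-enyl)phenyl]-3-[4-(methoxymethoxy)phenyl]prop-2-en-1-one | COCOc1ccc(/C=C/C(=O)c2c(OC)cc(OCOC)c(CC=C(C)C)c2OCOC)cc1
A2 | direct plan | (2R,3R)-3,7-dihydroxy-2-(4-hydroxyphenyl)-5-methoxy-8-(3-methylbut-2-enyl)chroman-4-one | COc1cc(O)c(CC=C(C)C)c2c1C(=O)[C@H](O)[C@@H](c1ccc(O)cc1)O2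
A3 | direct plan | (2R,3S,4R)-2-(4-hydroxyphenyl)-5-methoxy-8-(3-methylbut-2-enyl)chromane-3,4,7-triol (4α-ol, 3,4-trans) | COc1cc(O)c(CC=C(C)C)c2c1[C@@H](O)[C@H](O)[C@@H](c1ccc(O)cc1)O2
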